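**Plan**

- Locants: 3,7-dioxabicyclo[3.3.0]octane; C1/C5 = bridgehead carbinols, C2/C6 = ArCH, O3/O7 = ring oxygens, C4/C8 = CH2; ring A = C1-C2-O3-C4-C5, ring B = C5-C6-O7-C8-C1.
- Enabling feature: each bridgehead C–OH with its benzylic neighbour (C1/C2 and C5/C6) is a masked oxirane, and each ring oxygen (O3, O7) is the hydroxymethyl oxygen of the opposite half, lying γ to that benzylic carbon.
- Retrosynthesis: cut C2–O3 (last bond formed), then C6–O7, to reach a twofold-symmetric 2,2'-bioxirane; cut the epoxide C–O bonds to an (E,E)-2,3-dibenzylidenebutane-1,4-diol; cut both C=C bonds to two vanillin units and succinate.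
- Forward: twofold Stobbe condensation joins the chain, reduction gives the diene-diol, twofold asymmetric epoxidation follows, then one acid-triggered cascade closes ring B and finally ring A.
- Stereochemistry: C1 and C5 come from reagent-controlled Sharpless epoxidation (D-(−)-tartrate); C2 and C6 arise by inversion at the benzylic epoxide carbons, so they trace back to the (E)-alkene geometry.
- Helper groups: tosyl groups on the phenols keep the epoxide openings SN2-like and are removed last.

Key step: step 7

Remark on the chemistry: the sense of the titanium-tartrate epoxidation is taken from the empirical rule that L-(+)-tartrate gives 2S epoxy alcohols from primary allylic alcohols; the 2R,3R units needed here therefore call for D-(−)-tartrate.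

**Route**

Step 1
Reactants: 1 vanillin
Product: 2 3-methoxy-4-(methoxymethoxy)benzaldehyde
Conditions: MOMCl (1.3 equiv), i-Pr2NEt (1.5 equiv), CH2Cl2, 0 °C to rt
Reagents that add atoms: chloromethyl methyl ether, COCCl
Why: Williamson-type O-alkylation of the phenol gives a base-stable acetal that survives the alkoxide condensation of step 2 and falls off under the acid of step 3.

Step 2
Reactants: 2 3-methoxy-4-(methoxymethoxy)benzaldehyde (2.2 equiv); 3 dimethyl succinate
Product: 5 (2E,3E)-2,3-bis[3-methoxy-4-(methoxymethoxy)benzylidene]butanedioic acid, via mono-benzylidene half-ester 4 (not isolated)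
Conditions: KOt-Bu (3 equiv), t-BuOH, reflux; then 1 M HCl, 0 °C
Reagents that add atoms: none
Why: Twofold Stobbe condensation; each aldol adduct lactonises onto an ester and opens by elimination, which should give the (E)-alkene with the aryl group trans to the carboxyl group at both ends.

Step 3
Reactants: 5 (2E,3E)-2,3-bis[3-methoxy-4-(methoxymethoxy)benzylidene]butanedioic acid
Product: 6 dimethyl (2E,3E)-2,3-bis(4-hydroxy-3-methoxybenzylidene)butanedioate
Conditions: HCl (1.25 M in MeOH), reflux
Reagents that add atoms: methanol, CO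
Why: Fischer esterification of both acids and acid methanolysis of both MOM acetals should occur in one operation without touching the alkene geometry.

Step 4
Reactants: 6 dimethyl (2E,3E)-2,3-bis(4-hydroxy-3-methoxybenzylidene)butanedioate
Product: 7 dimethyl (2E,3E)-2,3-bis[3-methoxy-4-(tosyloxy)benzylidene]butanedioate
Conditions: TsCl (2.4 equiv), Et3N (3 equiv), DMAP (10 mol %), CH2Cl2, 0 °C to rt
Reagents that add atoms: p-toluenesulfonyl chloride, Cc1ccc(cc1)S(Cl)(=O)=O
Why: Phenol sulfonylation; the tosyloxy group resists hydride and Lewis acid and lowers the cation-stabilising power of the guaiacyl ring to about that of phenyl, which steps 6 and 7 require.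

Step 5
Reactants: 7 dimethyl (2E,3E)-2,3-bis[3-methoxy-4-(tosyloxy)benzylidene]butanedioate
Product: 8 (2E,3E)-2,3-bis[3-methoxy-4-(tosyloxy)benzylidene]butane-1,4-diol
Conditions: i-Bu2AlH (5 equiv), CH2Cl2, −78 °C; then aq. potassium sodium tartrate
Reagents that add atoms: none
Why: 1,2-Reduction of both α,β-unsaturated esters to allylic alcohols; aryl sulfonates and the trisubstituted alkenes should be inert, so each aryl group stays trans to its CH2OH.

Step 6
Reactants: 8 (2E,3E)-2,3-bis[3-methoxy-4-(tosyloxy)benzylidene]butane-1,4-diol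
Product: 10 [(2R,2'R,3R,3'R)-3,3'-bis[3-methoxy-4-(tosyloxy)phenyl]-2,2'-bioxirane-2,2'-diyl]dimethanol, via mono-epoxide 9 (not isolated)
Conditions: Ti(Oi-Pr)4 (0.3 equiv), D-(−)-diisopropyl tartrate (0.4 equiv), t-BuOOH (4 equiv, decane solution), 4 Å MS, CH2Cl2, −20 °C
Reagents that add atoms: tert-butyl hydroperoxide, CC(C)(C)OO
Why: Sharpless asymmetric epoxidation of two (E)-2-substituted 3-aryl allylic alcohol units; D-(−)-tartrate should give the 2R,3R epoxy alcohol at each unit, fixing the future C1 and C5 and the benzylic configuration that step 7 inverts. The second epoxidation of 9 is again reagent-controlled, and a wrong-face event ends mainly in the separable meso-type diastereomer, which should raise the enantiomeric purity of 10.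

Step 7
Reactants: 10 [(2R,2'R,3R,3'R)-3,3'-bis[3-methoxy-4-(tosyloxy)phenyl]-2,2'-bioxirane-2,2'-diyl]dimethanol
Product: 12 (1R,2S,5R,6S)-2,6-bis[3-methoxy-4-(tosyloxy)phenyl]-3,7-dioxabicyclo[3.3.0]octane-1,5-diol, via spiro-epoxy oxolane 11 (not isolated)
Conditions: CSA (0.2 equiv), CH2Cl2, 0 °C to rt
Reagents that add atoms: none
Why: Protonation of one oxirane lets the hydroxymethyl oxygen of the other half attack the benzylic carbon from the rear of the breaking C–O bond, which frees the C5 hydroxyl and closes ring B (C6–O7); the same event on 11 (oxygen of C4H2OH onto C2) closes ring A and frees the C1 hydroxyl. The closest known reaction type is the acid-catalysed cyclisation of 4-aryl-3,4-epoxy alcohols to 2-aryl-3-hydroxytetrahydrofurans. Both rings close in the 5-endo-tet mode at the epoxide, the only alternative being 4-exo attack at the fully substituted carbon. C2 and C6 are set by inversion of the (R)-benzylic epoxide carbons, which from the trans-epoxide geometry places each aryl group exo (cis to the neighbouring bridgehead OH); C1 and C5 keep the oxygens delivered in step 6, and the homochiral relation of the two oxiranes allows only the cis-fused bicycle. The step needs benzylic regioselectivity and clean inversion instead of ionisation: ring size secures the first, and the electron-withdrawing tosyloxy groups should secure the second and suppress semipinacol rearrangement.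

Step 8
Reactants: 12 (1R,2S,5R,6S)-2,6-bis[3-methoxy-4-(tosyloxy)phenyl]-3,7-dioxabicyclo[3.3.0]octane-1,5-diol
Product: 13 (1R,2S,5R,6S)-2,6-bis(4-hydroxy-3-methoxyphenyl)-3,7-dioxabicyclo[3.3.0]octane-1,5-diol
Conditions: KOH (6 equiv), MeOH/H2O (degassed), 60 °C; then aq. NH4Cl
Reagents that add atoms: none
Why: Hydroxide attacks sulfur of the aryl sulfonates (S–O cleavage), so no stereocentre is touched; the benzylic ring ethers and tertiary alcohols should be stable to base.

**Compound list**

1 | vanillin (4-hydroxy-3-methoxybenzaldehyde) | COc1cc(C=O)ccc1O | starting material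
2 | 3-methoxy-4-(methoxymethoxy)benzaldehyde | COCOc1ccc(C=O)cc1OC | intermediate
3 | dimethyl succinate | COC(=O)CCC(=O)OC | starting material
4 | (3E)-3-(methoxycarbonyl)-4-[3-methoxy-4-(methoxymethoxy)phenyl]but-3-enoic acid | COC(=O)/C(CC(O)=O)=C/c1ccc(OCOC)c(OC)c1 | intermediate
5 | (2E,3E)-2,3-bis[3-methoxy-4-(methoxymethoxy)benzylidene]butanedioic acid | OC(=O)/C(=C/c1ccc(OCOC)c(OC)c1)C(=C\c1ccc(OCOC)c(OC)c1)/C(O)=O | intermediate
6 | dimethyl (2E,3E)-2,3-bis(4-hydroxy-3-methoxybenzylidene)butanedioate | COC(=O)/C(=C/c1ccc(O)c(OC)c1)C(=C\c1ccc(O)c(OC)c1)/C(=O)OC | intermediate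
7 | dimethyl (2E,3E)-2,3-bis[3-methoxy-4-(tosyloxy)benzylidene]butanedioate | COC(=O)/C(=C/c1ccc(OS(=O)(=O)c2ccc(C)cc2)c(OC)c1)C(=C\c1ccc(OS(=O)(=O)c2ccc(C)cc2)c(OC)c1)/C(=O)OC | intermediate
8 | (2E,3E)-2,3-bis[3-methoxy-4-(tosyloxy)benzylidene]butane-1,4-diol (each aryl trans to its CH2OH) | OC/C(=C/c1ccc(OS(=O)(=O)c2ccc(C)cc2)c(OC)c1)C(=C\c1ccc(OS(=O)(=O)c2ccc(C)cc2)c(OC)c1)/CO | intermediate
9 | [(2R,3R)-2-{(1Z)-3-hydroxy-1-[3-methoxy-4-(tosyloxy)phenyl]prop-1-en-2-yl}-3-[3-methoxy-4-(tosyloxy)phenyl]oxiran-2-yl]methanol (mono-epoxide of 8) | COc1cc(ccc1OS(=O)(=O)c2ccc(C)cc2)[C@H]3O[C@@]3(CO)/C(CO)=C\c4ccc(OS(=O)(=O)c5ccc(C)cc5)c(OC)c4 | intermediate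
10 | [(2R,2'R,3R,3'R)-3,3'-bis[3-methoxy-4-(tosyloxy)phenyl]-2,2'-bioxirane-2,2'-diyl]dimethanol | COc1cc(ccc1OS(=O)(=O)c2ccc(C)cc2)[C@H]3O[C@@]3(CO)[C@]4(CO)O[C@@H]4c5ccc(OS(=O)(=O)c6ccc(C)cc6)c(OC)c5 | intermediate
11 | (2R,3R,6S,7R)-7-(hydroxymethyl)-2,6-bis[3-methoxy-4-(tosyloxy)phenyl]-1,5-dioxaspiro[2.4]heptan-7-ol (ring B closed, second oxirane intact) | COc1cc(ccc1OS(=O)(=O)c2ccc(C)cc2)[C@@H]3OC[C@]4(O[C@@H]4c5ccc(OS(=O)(=O)c6ccc(C)cc6)c(OC)c5)[C@@]3(O)CO | intermediate
12 | (1R,2S,5R,6S)-2,6-bis[3-methoxy-4-(tosyloxy)phenyl]-3,7-dioxabicyclo[3.3.0]octane-1,5-diol | COc1cc([C@@H]2OC[C@@]3(O)[C@H](c4ccc(OS(=O)(=O)c5ccc(C)cc5)c(OC)c4)OC[C@@]23O)ccc1OS(=O)(=O)c6ccc(C)cc6 | intermediate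
13 | (1R,2S,5R,6S)-2,6-bis(4-hydroxy-3-methoxyphenyl)-3,7-dioxabicyclo[3.3.0]octane-1,5-diol | COc1cc([C@@H]2OC[C@@]3(O)[C@H](c4ccc(O)c(OC)c4)OC[C@@]23O)ccc1O | target

**Count and risks**

Total steps: 8. Longest linear sequence: 8 steps (from vanillin).

Steps most likely to fail, with fallbacks:

1. Step 7. The tosyloxy-aryl groups may retard benzylic C–O cleavage so much that the cascade stalls after the first ring or diverts into semipinacol (Meinwald) rearrangement. Fallback: the order of events is changed so that the openings run with electron-rich aryl groups. Setting out from 10, the sulfonyl groups are removed first (Mg turnings, MeOH, 0 °C to rt) to give the bisphenol bis-epoxide F1. Its free para-hydroxyl groups make both benzylic carbons ionise readily (quinone-methide-type opening), so F1 should cyclise with PPTS in CH2Cl2 at 0 °C through the mono-cyclised bisphenol spiro-epoxide F2. The benzylic centres are then set by the kinetic preference for exo-aryl closure and no longer by strict inversion. The sequence comes back to the route at 13, and step 8 is not needed.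

2. Step 6. The 1,4-diol may bind titanium as a chelate, which would slow oxygen transfer and erode face selectivity in one or both epoxidations. Fallback: setting out from 8, a non-directed chiral dioxirane epoxidation is used: D-fructose-derived Shi ketone, Oxone (2KHSO5·KHSO4·K2SO4), K2CO3 buffer, MeCN/dimethoxymethane/H2O, 0 °C. Its face selection rests on the (E)-trisubstituted aryl alkene and not on the hydroxyl groups, and it has the same sense as the R benzylic carbons required. It passes through 9 and comes back to the route at 10.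

3. Step 2. The second condensation has to occur on the carboxylate of half-ester 4 and may be incomplete, or geometric isomers may form. Fallback: the two condensations are run separately. Setting out from 2 and 3, one Stobbe condensation (KOt-Bu, t-BuOH, rt) gives 4, which is isolated and esterified (MeI, K2CO3, DMF) to the mono-benzylidene diester F3. A second Stobbe condensation of F3 with 2 (KOt-Bu, t-BuOH, reflux) gives the bis-benzylidene half-ester F4. F4 is taken through the conditions of step 3 and comes back to the route at 6.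

Further compounds
F1 | step 7 | [(2R,2'R,3R,3'R)-3,3'-bis(4-hydroxy-3-methoxyphenyl)-2,2'-bioxirane-2,2'-diyl]dimethanol | COc1cc(ccc1O)[C@H]2O[C@@]2(CO)[C@]3(CO)O[C@@H]3c4ccc(O)c(OC)c4
F2 | step 7 | (2R,3R,6S,7R)-2,6-bis(4-hydroxy-3-methoxyphenyl)-7-(hydroxymethyl)-1,5-dioxaspiro[2.4]heptan-7-ol | COc1cc(ccc1O)[C@@H]2OC[C@]3(O[C@@H]3c4ccc(O)c(OC)c4)[C@@]2(O)CO
F0 | step 6 | none | none
F3 | step 2 | dimethyl (2E)-2-[3-methoxy-4-(methoxymethoxy)benzylidene]butanedioate | COC(=O)/C(CC(=O)OC)=C/c1ccc(OCOC)c(OC)c1
F4 | step 2 | (2E,3E)-4-methoxy-2,3-bis[3-methoxy-4-(methoxymethoxy)benzylidene]-4-oxobutanoic acid | COC(=O)/C(=C/c1ccc(OCOC)c(OC)c1)C(=C\c1ccc(OCOC)c(OC)c1)/C(O)=O
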